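The numbers in the tables stem from a simulated flask on assumed constants.

3 questions stand over this flask, in which starting material and coupling partner are stirred with free catalyst to give target.

the same everywhere: starting material 0.99 M; coupling partner 1.04 M
- eta: free catalyst 0.66 mM; run made earlier
- alpha: free catalyst 1.5 mM; run made earlier
- flask: free catalyst 0.99 mM; time 12 h

| run | time / h | starting material / % | target / % |
|---|---|---|---|
| eta | 0.500 | 0.3 | 93.0 |
| eta | 0.833 | 0 | 97.7 |
| eta | 1.33 | 0.4 | 100.3 |
| eta | 2.00 | 0.7 | 99.6 |
| eta | 3.00 | 0 | 100.5 |
| eta | 5.00 | 0 | 99.8 |
| eta | 8.00 | 0.4 | 100.5 |
| alpha | 0.500 | 0.1 | 99.4 |
| alpha | 0.833 | 0 | 99.4 |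
| alpha | 1.33 | 0.5 | 100.6 |
| alpha | 2.00 | 0.5 | 99.3 |
| alpha | 3.00 | 0.2 | 99.4 |
| alpha | 5.00 | 0 | 100.3 |
| alpha | 8.00 | 0 | 100.0 |

(scatter of a reading: 0.5 percentage points)

- why nothing more happens at 12 h, or that something still does (it is still moving / the coupling partner has run out first / no working catalyst is left / all of the starting material has reacted / forward and back rates have come level)
- share of the starting material used up at 12 h
- target at 12 h, in percent of the starting material charged

- the analysis behind the earlier runs scatters by 0.5 percentage points, standard deviation
- a reading or a percentage of target counts all its forms, free or not
- the reaction counts as stopped when no species that holds the starting material changes by six tenths of a point or more over the second half of the time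
- a reading of starting material is of its free form alone

Two numbers seem not to go together. The eta run held 0.66 mM of free catalyst against 0.99 M of starting material, yet it stood at 100.5 % target at 8.00 h, and the alpha run, with 1.5 mM, stood at 100.0 %. So each catalyst in the eta run went round about 1500 times, and its charge moved the pace (93.0 % against 99.4 % at 0.500 h) but not the end.

We therefore reckon the end from the charges, taking one coupling partner per starting material, with equal charges, a ratio of 1, as the point of reference. In this flask that ratio is 1.05: these equivalents, c(coupling partner) over c(starting material), cap target at the ratio when it lies below 1. Above 1, starting material is the limiting reagent, so we expect 4.81 % of the partner charge to remain.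

The forecast gives 100 % conversion and 100 % target at 12 h, the end being that all of the starting material has reacted, on the ground that “Even the lowest catalyst loading completes”.

The flask gives 100 % conversion and 100 % target: all of the starting material has reacted.

    catalyst intermediate B → catalyst intermediate C (k = 13.0 /s)
    starting material ⇌ dormant form (K = 6.40, k = 0.0250 /s)
    crystals ⇌ target, rate k3*(cs3 - [target]) while solid is left; crystals form when [target] > cs3 (solubility = 0.140 M, k = 0.0890 /s)
    coupling partner + catalyst intermediate A → catalyst intermediate B (k = 33.0 /M/s)
    starting material + free catalyst → catalyst intermediate A (k = 26.0 /M/s)
    catalyst intermediate C → free catalyst + target (k = 26.0 /s)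

In this flask, half of the turnover of starting material with free catalyst is done by 0.0756 h, far earlier than the 12 h allowed, and the end shows what equivalents of 1.05 foretold: starting material 0 %, and coupling partner 4.8 % of its charge against our 4.81 %. In the neighbour flask with 0.26 M of coupling partner, the equivalents are 0.263, and at the same time partner stands at 0 %, starting material at 10 %, and target at 26.3 %.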